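**Plan**

- Retrosynthesis (ring A = the resorcinol that ends as the monoacetate, ring B = the free resorcinol, chain numbered C1 at ring A to C16 at ring B): first the three aryl O–Si bonds and the acetate C–O bond are cut. Then the C7–C8 single bond is cut together with the geometry of C8=C9, giving a primary alkyl pinacol boronate (ring A, C1–C7) and an (E)-alkenyl iodide (ring B, C8–C16). Last come C9–C10 (acetylide alkylation) and the two ring–chain bonds.
- Enabling feature: C8=C9 is a cis-1,2-dialkylethene and C8 carries the CH2 group C7. This is the array formed when a primary alkyl group shifts from boron to the alkenyl carbon of an (E)-alkenyl boronate under iodine and boron and iodine then leave anti. Seven CH2 groups insulate each ring from the site, so ring A (one MOM, one TIPS ether) and ring B (two TIPS ethers) arrive already differentiated.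
- Forward: 5-bromoresorcinol serves both halves. Ring–chain bonds come from Cu-catalysed Grignard alkylation, boron at C7 from hydroboration, and C8/C9 from trimethylsilylacetylene followed by hydrozirconation–iodination. After the Zweifel union, MOM is removed, the acetate installed, and TIPS removed.
- Stereochemistry: the only stereo-element is the Z alkene. The E-iodide comes from syn hydrozirconation and is inverted stereospecifically to Z in the union; the target has no stereocentres.

Key step: step 10

Remark: the two oxygens of ring A are equivalent by symmetry, so it is immaterial which of them ends as the acetate. TIPS = tri(propan-2-yl)silyl, MOM = methoxymethyl, Bpin = 4,4,5,5-tetramethyl-1,3,2-dioxaborolan-2-yl.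

**Route**

Step 1
Reactants: 1 5-bromobenzene-1,3-diol
Product: 2 3-bromo-5-(triisopropylsilyloxy)phenol
Conditions: iPr3SiCl (1.0 equiv), imidazole (2.2 equiv), DMF, 0 °C → rt
Reagents that add atoms: chlorotri(propan-2-yl)silane (iPr3SiCl), CC(C)[Si](Cl)(C(C)C)C(C)C
Why: Imidazole-promoted silyl ether formation at a phenol; with one equivalent of chlorosilane the two equivalent hydroxyl groups react statistically, and the monoether should separate from diol and bis-ether by chromatography.

Step 2
Reactants: 2 3-bromo-5-(triisopropylsilyloxy)phenol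
Product: 3 1-bromo-3-(methoxymethoxy)-5-(triisopropylsilyloxy)benzene
Conditions: MOMCl (1.3 equiv), iPr2NEt (2 equiv), CH2Cl2, 0 °C → rt
Reagents that add atoms: chloromethyl methyl ether (MOMCl), COCCl
Why: Williamson-type O-alkylation of the remaining phenol with the reactive α-chloro ether (MOM acetal protection), which should leave the aryl silyl ether and the C–Br bond untouched.

Step 3
Reactants: 3 1-bromo-3-(methoxymethoxy)-5-(triisopropylsilyloxy)benzene; 4 7-bromohept-1-ene
Product: 6 1-(hept-6-en-1-yl)-3-(methoxymethoxy)-5-(triisopropylsilyloxy)benzene, via arylmagnesium bromide 5 (not isolated)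
Conditions: Mg turnings, LiCl, THF, rt; then 4 (1.2 equiv), Li2CuCl4 (3 mol %), THF/NMP, 0 °C → rt
Reagents that add atoms: none
Why: LiCl-assisted Grignard formation at the aryl C–Br bond followed by copper-catalysed Kumada-type sp2–sp3 cross-coupling with the primary bromide forms the ring A–C1 bond; the MOM and TIPS ethers and the terminal alkene are inert to both stages.

Step 4
Reactants: 6 1-(hept-6-en-1-yl)-3-(methoxymethoxy)-5-(triisopropylsilyloxy)benzene
Product: 7 2-{7-[3-(methoxymethoxy)-5-(triisopropylsilyloxy)phenyl]heptyl}-4,4,5,5-tetramethyl-1,3,2-dioxaborolane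
Conditions: HBpin (1.3 equiv), [Ir(cod)Cl]2 (1.5 mol %), dppm (3 mol %), CH2Cl2, rt
Reagents that add atoms: pinacolborane (HBpin), CC1(C)OBOC1(C)C
Why: Iridium-catalysed anti-Markovnikov hydroboration of a terminal alkene with pinacolborane should place boron on the terminal carbon (future C7) and tolerates aryl ethers and acetals.

Step 5
Reactants: 1 5-bromobenzene-1,3-diol
Product: 8 1-bromo-3,5-bis(triisopropylsilyloxy)benzene
Conditions: iPr3SiCl (2.3 equiv), imidazole (4.5 equiv), DMF, rt
Reagents that add atoms: chlorotri(propan-2-yl)silane (iPr3SiCl), CC(C)[Si](Cl)(C(C)C)C(C)C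
Why: Exhaustive silyl ether formation at both phenols gives a ring B building block that is stable to organometallic reagents and mild base.

Step 6
Reactants: 8 1-bromo-3,5-bis(triisopropylsilyloxy)benzene; 9 1,7-dibromoheptane
Product: 11 1-(7-bromoheptyl)-3,5-bis(triisopropylsilyloxy)benzene, via arylmagnesium bromide 10 (not isolated)
Conditions: Mg turnings, LiCl, THF, rt; then addition to 9 (4 equiv), Li2CuCl4 (3 mol %), THF/NMP, 0 °C → rt
Reagents that add atoms: none
Why: Grignard formation and copper-catalysed Kumada-type sp2–sp3 coupling as in step 3 form the ring B–C16 bond; the fourfold excess of dibromide should hold the reaction at monosubstitution and keep one C–Br bond for step 7.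

Step 7
Reactants: 11 1-(7-bromoheptyl)-3,5-bis(triisopropylsilyloxy)benzene; 12 ethynyl(trimethyl)silane
Product: 14 {9-[3,5-bis(triisopropylsilyloxy)phenyl]non-1-yn-1-yl}trimethylsilane, via lithium (trimethylsilyl)acetylide 13 (not isolated)
Conditions: 12 (1.5 equiv), n-BuLi (1.4 equiv), THF, −78 °C; then 11, DMPU, −78 °C → rt
Reagents that add atoms: none
Why: SN2 alkylation of a lithium acetylide with a primary alkyl bromide in a dipolar cosolvent forms C9–C10; the silyl cap prevents dialkylation and the hindered aryl TIPS ethers should not be attacked by the carbon nucleophile.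

Step 8
Reactants: 14 {9-[3,5-bis(triisopropylsilyloxy)phenyl]non-1-yn-1-yl}trimethylsilane
Product: 15 1-(non-8-yn-1-yl)-3,5-bis(triisopropylsilyloxy)benzene
Conditions: K2CO3 (0.3 equiv), MeOH/THF 1:1, rt
Reagents that add atoms: none
Why: Base-catalysed methanolytic protodesilylation of the alkynyl C–SiMe3 bond, which is far more labile at room temperature than the hindered aryl O–Si(iPr)3 bonds.

Step 9
Reactants: 15 1-(non-8-yn-1-yl)-3,5-bis(triisopropylsilyloxy)benzene
Product: 17 1-[(E)-9-iodonon-8-en-1-yl]-3,5-bis(triisopropylsilyloxy)benzene, via (E)-alkenylzirconocene chloride 16 (not isolated)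
Conditions: Cp2Zr(H)Cl (1.3 equiv), THF, rt; then I2 (1.3 equiv), THF, 0 °C
Reagents that add atoms: iodine, II
Why: Hydrozirconation of the terminal alkyne with the Schwartz reagent is a syn, anti-Markovnikov addition that gives the (E)-1-alkenylzirconium species, and iodinolysis of the C–Zr bond proceeds with retention to the E-iodide.

Step 10
Reactants: 17 1-[(E)-9-iodonon-8-en-1-yl]-3,5-bis(triisopropylsilyloxy)benzene; 7 2-{7-[3-(methoxymethoxy)-5-(triisopropylsilyloxy)phenyl]heptyl}-4,4,5,5-tetramethyl-1,3,2-dioxaborolane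
Product: 21 (Z)-1-[3-(methoxymethoxy)-5-(triisopropylsilyloxy)phenyl]-16-[3,5-bis(triisopropylsilyloxy)phenyl]hexadec-8-ene, via (E)-alkenyllithium 18 (not isolated), via lithium alkenyl(alkyl)boronate complex 19 (not isolated), via β-iodoalkyl boronic ester 20 (not isolated)
Conditions: 17 (1.2 equiv), t-BuLi (2.4 equiv), THF, −78 °C; then 7, THF, −78 °C; I2 (1.2 equiv), THF/MeOH, −78 °C; NaOMe (3 equiv), MeOH, −78 °C → rt; aq. Na2S2O3
Reagents that add atoms: none
Why: Iodine–lithium exchange on 17 gives the configurationally stable (E)-alkenyllithium 18, which adds to the empty p-orbital on boron of 7 to give the tetracoordinate boronate complex 19. Iodine then attacks the electron-rich alkenyl π-bond of 19 and the primary alkyl group (C7) migrates from boron to C8 anti to the forming C9–I bond (1,2-metallate rearrangement) to give 20, after which methoxide adds to boron and boron and iodine leave in an antiperiplanar elimination. The closest known reaction type is the Zweifel olefination of alkyl pinacol boronic esters with alkenyllithium reagents; no ring is closed and no stereocentre remains in the product. The Z geometry of C8=C9 is controlled by the E geometry of 17 together with the anti-addition/anti-elimination course, which inverts the alkene geometry stereospecifically. The step needs exclusive migration of C7, secured because it is the only carbon ligand on boron besides the alkenyl group, and selectivity of iodine for the boronate π-bond over the silyloxy arenes, secured by the much higher nucleophilicity of the ate complex at −78 °C and by keeping iodine near one equivalent.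

Step 11
Reactants: 21 (Z)-1-[3-(methoxymethoxy)-5-(triisopropylsilyloxy)phenyl]-16-[3,5-bis(triisopropylsilyloxy)phenyl]hexadec-8-ene
Product: 22 3-{(Z)-16-[3,5-bis(triisopropylsilyloxy)phenyl]hexadec-8-en-1-yl}-5-(triisopropylsilyloxy)phenol
Conditions: conc. HCl (cat.), MeOH/THF, 40 °C
Reagents that add atoms: none
Why: Acid-catalysed acetal exchange (methanolysis of the aryl MOM ether) should free the one ring A oxygen, because aryl triisopropylsilyl ethers cleave slowly under protic acid and the isolated Z alkene does not isomerise.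

Step 12
Reactants: 22 3-{(Z)-16-[3,5-bis(triisopropylsilyloxy)phenyl]hexadec-8-en-1-yl}-5-(triisopropylsilyloxy)phenol
Product: 23 3-{(Z)-16-[3,5-bis(triisopropylsilyloxy)phenyl]hexadec-8-en-1-yl}-5-(triisopropylsilyloxy)phenyl acetate
Conditions: Ac2O (1.5 equiv), pyridine, DMAP (5 mol %), CH2Cl2, 0 °C → rt
Reagents that add atoms: acetic anhydride, CC(=O)OC(C)=O
Why: DMAP-catalysed esterification of the single free phenol places the acetate on ring A regiospecifically, because every other oxygen is still silylated.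

Step 13
Reactants: 23 3-{(Z)-16-[3,5-bis(triisopropylsilyloxy)phenyl]hexadec-8-en-1-yl}-5-(triisopropylsilyloxy)phenyl acetate
Product: 24 Oncostemonol B, 3-[(Z)-16-(3,5-dihydroxyphenyl)hexadec-8-en-1-yl]-5-hydroxyphenyl acetate
Conditions: HF·pyridine (excess), pyridine, THF, 0 °C → rt; pH 7 buffer work-up
Reagents that add atoms: none
Why: Fluoride-mediated Si–O cleavage driven by Si–F bond formation under acidic, non-nucleophilic conditions should remove the three aryl silyl ethers without forming phenoxide, so the aryl acetate is neither hydrolysed nor transferred and the Z alkene is untouched.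

**Compound list**

1 | 5-bromobenzene-1,3-diol (5-bromoresorcinol) | Oc1cc(O)cc(Br)c1 | starting material
2 | 3-bromo-5-(triisopropylsilyloxy)phenol | Oc1cc(Br)cc(O[Si](C(C)C)(C(C)C)C(C)C)c1 | intermediate
3 | 1-bromo-3-(methoxymethoxy)-5-(triisopropylsilyloxy)benzene | COCOc1cc(Br)cc(O[Si](C(C)C)(C(C)C)C(C)C)c1 | intermediate
4 | 7-bromohept-1-ene | C=CCCCCCBr | starting material
5 | [3-(methoxymethoxy)-5-(triisopropylsilyloxy)phenyl]magnesium bromide | COCOc1cc([Mg]Br)cc(O[Si](C(C)C)(C(C)C)C(C)C)c1 | intermediate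
6 | 1-(hept-6-en-1-yl)-3-(methoxymethoxy)-5-(triisopropylsilyloxy)benzene | COCOc1cc(CCCCCC=C)cc(O[Si](C(C)C)(C(C)C)C(C)C)c1 | intermediate
7 | 2-{7-[3-(methoxymethoxy)-5-(triisopropylsilyloxy)phenyl]heptyl}-4,4,5,5-tetramethyl-1,3,2-dioxaborolane | COCOc1cc(CCCCCCCB2OC(C)(C)C(C)(C)O2)cc(O[Si](C(C)C)(C(C)C)C(C)C)c1 | intermediate
8 | 1-bromo-3,5-bis(triisopropylsilyloxy)benzene | Brc1cc(O[Si](C(C)C)(C(C)C)C(C)C)cc(O[Si](C(C)C)(C(C)C)C(C)C)c1 | intermediate
9 | 1,7-dibromoheptane | BrCCCCCCCBr | starting material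
10 | [3,5-bis(triisopropylsilyloxy)phenyl]magnesium bromide | Br[Mg]c1cc(O[Si](C(C)C)(C(C)C)C(C)C)cc(O[Si](C(C)C)(C(C)C)C(C)C)c1 | intermediate
11 | 1-(7-bromoheptyl)-3,5-bis(triisopropylsilyloxy)benzene | BrCCCCCCCc1cc(O[Si](C(C)C)(C(C)C)C(C)C)cc(O[Si](C(C)C)(C(C)C)C(C)C)c1 | intermediate
12 | ethynyl(trimethyl)silane | C#C[Si](C)(C)C | starting material
13 | lithium (trimethylsilyl)acetylide | [Li]C#C[Si](C)(C)C | intermediate
14 | {9-[3,5-bis(triisopropylsilyloxy)phenyl]non-1-yn-1-yl}trimethylsilane | C[Si](C)(C)C#CCCCCCCCc1cc(O[Si](C(C)C)(C(C)C)C(C)C)cc(O[Si](C(C)C)(C(C)C)C(C)C)c1 | intermediate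
15 | 1-(non-8-yn-1-yl)-3,5-bis(triisopropylsilyloxy)benzene | C#CCCCCCCCc1cc(O[Si](C(C)C)(C(C)C)C(C)C)cc(O[Si](C(C)C)(C(C)C)C(C)C)c1 | intermediate
16 | chlorobis(cyclopentadienyl){(E)-9-[3,5-bis(triisopropylsilyloxy)phenyl]non-1-en-1-yl}zirconium (cyclopentadienyl rings drawn σ-bonded) | Cl[Zr](/C=C/CCCCCCCc1cc(O[Si](C(C)C)(C(C)C)C(C)C)cc(O[Si](C(C)C)(C(C)C)C(C)C)c1)(C2C=CC=C2)C2C=CC=C2 | intermediate
17 | 1-[(E)-9-iodonon-8-en-1-yl]-3,5-bis(triisopropylsilyloxy)benzene | I/C=C/CCCCCCCc1cc(O[Si](C(C)C)(C(C)C)C(C)C)cc(O[Si](C(C)C)(C(C)C)C(C)C)c1 | intermediate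
18 | {(E)-9-[3,5-bis(triisopropylsilyloxy)phenyl]non-1-en-1-yl}lithium | [Li]/C=C/CCCCCCCc1cc(O[Si](C(C)C)(C(C)C)C(C)C)cc(O[Si](C(C)C)(C(C)C)C(C)C)c1 | intermediate
19 | lithium boronate complex of 7 and 18 (boron bearing pinacolate, the C1–C7 alkyl group and the (E)-alkenyl group) | [Li+].COCOc1cc(CCCCCCC[B-]2(/C=C/CCCCCCCc3cc(O[Si](C(C)C)(C(C)C)C(C)C)cc(O[Si](C(C)C)(C(C)C)C(C)C)c3)OC(C)(C)C(C)(C)O2)cc(O[Si](C(C)C)(C(C)C)C(C)C)c1 | intermediate
20 | 2-{(8S*,9S*)-9-iodo-1-[3-(methoxymethoxy)-5-(triisopropylsilyloxy)phenyl]-16-[3,5-bis(triisopropylsilyloxy)phenyl]hexadecan-8-yl}-4,4,5,5-tetramethyl-1,3,2-dioxaborolane (racemic, one enantiomer drawn) | COCOc1cc(CCCCCCC[C@H](B2OC(C)(C)C(C)(C)O2)[C@@H](I)CCCCCCCc3cc(O[Si](C(C)C)(C(C)C)C(C)C)cc(O[Si](C(C)C)(C(C)C)C(C)C)c3)cc(O[Si](C(C)C)(C(C)C)C(C)C)c1 | intermediate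
21 | (Z)-1-[3-(methoxymethoxy)-5-(triisopropylsilyloxy)phenyl]-16-[3,5-bis(triisopropylsilyloxy)phenyl]hexadec-8-ene | COCOc1cc(CCCCCCC/C=C\CCCCCCCc2cc(O[Si](C(C)C)(C(C)C)C(C)C)cc(O[Si](C(C)C)(C(C)C)C(C)C)c2)cc(O[Si](C(C)C)(C(C)C)C(C)C)c1 | intermediate
22 | 3-{(Z)-16-[3,5-bis(triisopropylsilyloxy)phenyl]hexadec-8-en-1-yl}-5-(triisopropylsilyloxy)phenol | Oc1cc(CCCCCCC/C=C\CCCCCCCc2cc(O[Si](C(C)C)(C(C)C)C(C)C)cc(O[Si](C(C)C)(C(C)C)C(C)C)c2)cc(O[Si](C(C)C)(C(C)C)C(C)C)c1 | intermediate
23 | 3-{(Z)-16-[3,5-bis(triisopropylsilyloxy)phenyl]hexadec-8-en-1-yl}-5-(triisopropylsilyloxy)phenyl acetate | CC(=O)Oc1cc(CCCCCCC/C=C\CCCCCCCc2cc(O[Si](C(C)C)(C(C)C)C(C)C)cc(O[Si](C(C)C)(C(C)C)C(C)C)c2)cc(O[Si](C(C)C)(C(C)C)C(C)C)c1 | intermediate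
24 | Oncostemonol B, 3-[(Z)-16-(3,5-dihydroxyphenyl)hexadec-8-en-1-yl]-5-hydroxyphenyl acetate | CC(=O)Oc1cc(O)cc(CCCCCCC/C=C\CCCCCCCc2cc(O)cc(O)c2)c1 | target

**Summary and risks**

Total step count: 13. Longest linear sequence: 9 steps (steps 5, 6, 7, 8, 9, 10, 11, 12, 13; 1 → 8 → 11 → 14 → 15 → 17 → 21 → 22 → 23 → 24).

Steps most likely to fail:

Step 10. The boronate complex may form incompletely if the alkenyllithium is quenched by adventitious protons. Iodine, or methyl hypoiodite formed with methoxide, may iodinate the electron-rich silyloxy rings, and methoxide may begin to cleave aryl Si–O bonds during the elimination. The fallback forms the same C7–C8 bond at the alkyne oxidation level; it sets out from 3 (through its Grignard reagent 5) and from 15 and comes back to the route at 21. Grignard reagent 5 would be coupled with an excess of 1,7-dibromoheptane 9 under Li2CuCl4 catalysis to give 1-(7-bromoheptyl)-3-(methoxymethoxy)-5-(triisopropylsilyloxy)benzene F1. Alkyne 15 would be deprotonated with n-BuLi in THF at −78 °C to {9-[3,5-bis(triisopropylsilyloxy)phenyl]non-1-yn-1-yl}lithium F2 and alkylated with F1 in THF/DMPU to 1-[3-(methoxymethoxy)-5-(triisopropylsilyloxy)phenyl]-16-[3,5-bis(triisopropylsilyloxy)phenyl]hexadec-8-yne F3. Semi-hydrogenation of F3 (H2, Pd/CaCO3 poisoned with Pb(OAc)2, quinoline, hexane/EtOAc; Lindlar reduction, syn addition) should give 21.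

Step 11. One or more aryl silyl ethers may be lost together with the MOM group under protic acid, which would erase the differentiation of the four oxygens. The fallback gives up the differentiation and uses the symmetry of the parent; it sets out from 21 and comes back at 24. Exhaustive deprotection of 21 (HCl in MeOH/THF, then HF·pyridine) would give 5,5'-[(Z)-hexadec-8-ene-1,16-diyl]di(benzene-1,3-diol) F4, whose four hydroxyl groups are equivalent by symmetry. Acetylation with a deficit of Ac2O (pyridine, CH2Cl2, −20 °C) then gives 24 as the only possible monoacetate. Over-acetylated material would be returned to F4 with K2CO3/MeOH and recycled.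

Step 6. Magnesium insertion into the hindered, electron-rich aryl bromide may be sluggish, and biaryl homocoupling or double arylation of the dibromide may compete. The fallback builds the ring B–C16 bond by alkyne coupling and reduction; it sets out from 8 and comes back at 11. Sonogashira coupling of 8 with commercial hept-6-yn-1-ol (PdCl2(PPh3)2, CuI, Et3N, 70 °C) would give 7-[3,5-bis(triisopropylsilyloxy)phenyl]hept-6-yn-1-ol F5. Hydrogenation (H2, Pd/C, EtOAc) would give 7-[3,5-bis(triisopropylsilyloxy)phenyl]heptan-1-ol F6, and Appel bromination (CBr4, PPh3, CH2Cl2, 0 °C) would give 11.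

Further compounds

F1 | step 10 | 1-(7-bromoheptyl)-3-(methoxymethoxy)-5-(triisopropylsilyloxy)benzene | COCOc1cc(CCCCCCCBr)cc(O[Si](C(C)C)(C(C)C)C(C)C)c1
F2 | step 10 | {9-[3,5-bis(triisopropylsilyloxy)phenyl]non-1-yn-1-yl}lithium | [Li]C#CCCCCCCCc1cc(O[Si](C(C)C)(C(C)C)C(C)C)cc(O[Si](C(C)C)(C(C)C)C(C)C)c1
F3 | step 10 | 1-[3-(methoxymethoxy)-5-(triisopropylsilyloxy)phenyl]-16-[3,5-bis(triisopropylsilyloxy)phenyl]hexadec-8-yne | COCOc1cc(CCCCCCCC#CCCCCCCCc2cc(O[Si](C(C)C)(C(C)C)C(C)C)cc(O[Si](C(C)C)(C(C)C)C(C)C)c2)cc(O[Si](C(C)C)(C(C)C)C(C)C)c1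
F4 | step 11 | 5,5'-[(Z)-hexadec-8-ene-1,16-diyl]di(benzene-1,3-diol) | Oc1cc(O)cc(CCCCCCC/C=C\CCCCCCCc2cc(O)cc(O)c2)c1
F5 | step 6 | 7-[3,5-bis(triisopropylsilyloxy)phenyl]hept-6-yn-1-ol | OCCCCCC#Cc1cc(O[Si](C(C)C)(C(C)C)C(C)C)cc(O[Si](C(C)C)(C(C)C)C(C)C)c1
F6 | step 6 | 7-[3,5-bis(triisopropylsilyloxy)phenyl]heptan-1-ol | OCCCCCCCc1cc(O[Si](C(C)C)(C(C)C)C(C)C)cc(O[Si](C(C)C)(C(C)C)C(C)C)c1
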